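**Retrosynthetic overview**
- Target 18 comes from allylic alcohol 17 by a late face-selective epoxidation (C–O), 17 from enone 16 by Luche reduction, and the 2-acetate from a silyl ether.
- The C6 anisoate and the C6 stereocentre are made together from tertiary β-hydroxy ketone 10 and p-anisaldehyde by one directed reductive acyloxylation (the key C–O bond step, new).
- 10 comes from triketone 7 by double O-silylation and isopropyl addition to C4.
- 7 comes from glycol cleavage of the cyclobutane-diol photoadduct 6, itself the [2+2] adduct of enone 3 and bis(silyloxy)cyclopentene 5.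
- Ring order: the cyclopentane (from 1) comes first, then the 5-4-5 tricycle, then the seven-membered ring by opening the cyclobutane.

Convention: bicyclic compounds carry daucane numbering (C1 = ring-fusion carbon with CH3-15; C2–C4 = five-membered ring, C4 carries the isopropyl C11–C13; C5 = ring-fusion CH; C6–C10 = seven-membered ring, C8 carries CH3-14).
Assumption: 1, 4 and 11 are bought; 6–13 are carried as C8-epimer mixtures that converge in step 9.

**Step 1**
Reactants: 1 (R)-4-[(tert-butyldimethylsilyl)oxy]cyclopent-2-en-1-one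
Product: 2 (3R,4R)-4-[(tert-butyldimethylsilyl)oxy]-3-methyl-1-[(trimethylsilyl)oxy]cyclopent-1-ene
Conditions: MeMgBr, CuBr·SMe2 (5 mol %), TMSCl, DMPU, THF, −78 °C
Reagents that add atoms: methylmagnesium bromide C[Mg]Br; chlorotrimethylsilane C[Si](C)(C)Cl
Why: Cu-catalysed conjugate addition with in situ silyl trapping puts CH3 trans to OTBS and gives the enol ether regiospecifically (this new centre becomes sp2 again in step 2).

**Step 2**
Reactants: 2 (3R,4R)-4-[(tert-butyldimethylsilyl)oxy]-3-methyl-1-[(trimethylsilyl)oxy]cyclopent-1-ene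
Product: 3 (R)-4-[(tert-butyldimethylsilyl)oxy]-3-methylcyclopent-2-en-1-one
Conditions: Pd(OAc)2 (10 mol %), O2 (1 atm), DMSO, rt
Reagents that add atoms: none
Why: Saegusa–Ito oxidation of the regiodefined silyl enol ether restores the enone with the β-methyl in place; the silyloxy stereocentre is not touched.

**Step 3**
Reactants: 4 dimethyl 3-methylpentanedioate
Product: 5 4-methyl-1,2-bis[(trimethylsilyl)oxy]cyclopent-1-ene
Conditions: Na, TMSCl, toluene, reflux
Reagents that add atoms: chlorotrimethylsilane C[Si](C)(C)Cl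
Why: Acyloin condensation with silyl trapping (Rühlmann variant) gives the symmetric enediol bis-silyl ether that supplies C6–C10 with oxygen on C6 and C10.

**Step 4**
Reactants: 3 (R)-4-[(tert-butyldimethylsilyl)oxy]-3-methylcyclopent-2-en-1-one; 5 4-methyl-1,2-bis[(trimethylsilyl)oxy]cyclopent-1-ene
Product: 6 5-[(tert-butyldimethylsilyl)oxy]-6,9-dimethyl-1,7-bis[(trimethylsilyl)oxy]tricyclo[5.3.0.0^2,6]decan-3-one (cis-anti-cis; cyclobutane anti to OTBS, so 6-CH3 and 5-OTBS are cis; C9 epimers)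
Conditions: hν (366 nm), 5 (5 equiv), CH2Cl2, −30 °C
Reagents that add atoms: none
Why: Enone–alkene [2+2] photocycloaddition; the symmetric electron-rich alkene adds to the enone face opposite the silyloxy group, which sets C1 (CH3 cis to 2-OTBS), and the other new centres are erased in steps 5 and 9.

**Step 5**
Reactants: 6 photoadduct (tricyclic bis-TMS ether)
Product: 7 (1R,2R)-2-[(tert-butyldimethylsilyl)oxy]-11,12,13-trinordaucane-4,6,10-trione (C5 enolised, C8 epimers)
Conditions: H5IO6, THF–H2O, 0 °C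
Reagents that add atoms: none
Why: Aqueous periodic acid hydrolyses the two tertiary TMS ethers and cleaves the cis-cyclobutane-1,2-diol (Malaprade glycol cleavage), opening the four-membered ring into the seven-membered ring and leaving C5 as the stereolabile CH of a 1,3-diketone.

**Step 6**
Reactants: 7 (1R,2R)-2-[(tert-butyldimethylsilyl)oxy]-11,12,13-trinordaucane-4,6,10-trione
Product: 8 (1R,2R)-2,6,10-tris[(tert-butyldimethylsilyl)oxy]-11,12,13-trinordauca-5,9-dien-4-one
Conditions: TBSOTf (2.3 equiv), Et3N, CH2Cl2, −78 → 0 °C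
Reagents that add atoms: tert-butyldimethylsilyl trifluoromethanesulfonate CC(C)(C)[Si](C)(C)OS(=O)(=O)C(F)(F)F
Why: Soft enolisation and O-silylation; the 4,6-diketone gives the vinylogous silyl ester with C5=C6 endocyclic to the seven-membered ring and exocyclic to the cyclopentanone (the preferred enol of a 2-acylcyclopentanone, reachable by O-to-O silyl shift), and the C10 ketone can only enolise towards C9, so C4 is left as the sole carbonyl.

**Step 7**
Reactants: 8 (1R,2R)-2,6,10-tris[(tert-butyldimethylsilyl)oxy]-11,12,13-trinordauca-5,9-dien-4-one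
Product: 10 (1R,2R,4R,5R)-2-[(tert-butyldimethylsilyl)oxy]-4-hydroxydaucane-6,10-dione, via C4 isopropyl carbinol bis(silyl enol ether) 9 (not isolated)
Conditions: iPrMgCl, CeCl3 (anhydrous), THF, −78 °C; then AcOH, TBAF, THF, −20 → 0 °C
Reagents that add atoms: isopropylmagnesium chloride CC(C)[Mg]Cl
Why: Organocerium 1,2-addition to the only carbonyl (a Stork–Danheiser-type addition without the acid step) occurs on the face opposite the angular CH3 and the 2-OTBS group, which sets C4 (OH cis to CH3), and buffered fluoride then frees both enol ethers with C5 settling as the trans ring fusion (iPr and C6 anti, 4-OH hydrogen-bonded to the C6 carbonyl).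

**Step 8**
Reactants: 10 (1R,2R,4R,5R)-2-[(tert-butyldimethylsilyl)oxy]-4-hydroxydaucane-6,10-dione; 11 4-methoxybenzaldehyde
Product: 13 (1R,2R,4R,5S,6S)-2-[(tert-butyldimethylsilyl)oxy]-4-hydroxy-10-oxodaucan-6-yl 4-methoxybenzoate, via tertiary 4-O-anisoate 12 (not isolated)
Conditions: 11 (6 equiv), SmI2 (30 mol %), THF, −10 °C; then 40 °C
Reagents that add atoms: none
Why: Proposed new method: a tertiary-carbinol-directed Tishchenko reductive acyloxylation with built-in 1,3-acyl shift — the Sm(III) alkoxide of the C4 tertiary alcohol adds to the aldehyde, the hemiacetal C–H is delivered through a Sm-bridged six-membered transition state to the C6 carbonyl from the face of the C4 oxygen (6-O anti to 4-O, C6 = S), and the Sm alkoxide formed at C6 then takes the anisoyl group from the hindered tertiary oxygen through a six-membered orthoester to give the secondary ester; the closest known reaction is the Evans–Tishchenko reduction of secondary β-hydroxy ketones (with base-mediated O-to-O acyl migration), not shown for a tertiary carbinol as the directing group with programmed acyl transfer.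

**Step 9**
Reactants: 13 (1R,2R,4R,5S,6S)-2-[(tert-butyldimethylsilyl)oxy]-4-hydroxy-10-oxodaucan-6-yl 4-methoxybenzoate
Product: 14 (1R,2R,4R,5S,6S)-2-[(tert-butyldimethylsilyl)oxy]-4-hydroxy-10-oxodauc-8-en-6-yl 4-methoxybenzoate
Conditions: IBX (2.2 equiv), DMSO, 65 °C
Reagents that add atoms: none
Why: IBX α,β-dehydrogenation of the only ketone; C10 can enolise only towards C9 because C1 is quaternary, so the 8,9-enone forms regiospecifically and both C8 epimers converge.

**Step 10**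
Reactants: 14 (1R,2R,4R,5S,6S)-2-[(tert-butyldimethylsilyl)oxy]-4-hydroxy-10-oxodauc-8-en-6-yl 4-methoxybenzoate
Product: 15 (1R,2R,4R,5S,6S)-2,4-dihydroxy-10-oxodauc-8-en-6-yl 4-methoxybenzoate
Conditions: HF·pyridine, THF, 0 °C → rt
Reagents that add atoms: none
Why: Fluoride-mediated Si–O cleavage under mildly acidic conditions spares the anisoate, the enone and the tertiary alcohol and avoids base that could trigger retro-aldol of the 2-hydroxy-10-ketone.

**Step 11**
Reactants: 15 (1R,2R,4R,5S,6S)-2,4-dihydroxy-10-oxodauc-8-en-6-yl 4-methoxybenzoate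
Product: 16 (1R,2R,4R,5S,6S)-2-acetoxy-4-hydroxy-10-oxodauc-8-en-6-yl 4-methoxybenzoate
Conditions: Ac2O, pyridine, DMAP (cat.), CH2Cl2, 0 °C
Reagents that add atoms: acetic anhydride CC(=O)OC(C)=O
Why: DMAP-catalysed acetylation of the only secondary alcohol (C10 is still a ketone); the tertiary 4-OH does not react at 0 °C.

**Step 12**
Reactants: 16 (1R,2R,4R,5S,6S)-2-acetoxy-4-hydroxy-10-oxodauc-8-en-6-yl 4-methoxybenzoate
Product: 17 (1S,2R,4R,5S,6S,10S)-2-acetoxy-4,10-dihydroxydauc-8-en-6-yl 4-methoxybenzoate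
Conditions: NaBH4, CeCl3·7H2O, MeOH, −78 °C
Reagents that add atoms: none
Why: Luche 1,2-reduction; hydride adds to C10 from the face opposite the axial angular CH3, giving 10-OH cis to CH3 (S here, R in the target after the CIP priority change), and the esters survive at −78 °C.

**Step 13**
Reactants: 17 (1S,2R,4R,5S,6S,10S)-2-acetoxy-4,10-dihydroxydauc-8-en-6-yl 4-methoxybenzoate
Product: 18 (1S,2R,4R,5S,6S,8R,9S,10R)-2-acetoxy-8,9-epoxy-4,10-dihydroxydaucan-6-yl 4-methoxybenzoate (CNP0371526.1)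
Conditions: DMDO (1.2 equiv, acetone solution), acetone–MeOH 9:1, −20 → 0 °C
Reagents that add atoms: dimethyldioxirane CC1(C)OO1
Why: Electrophilic epoxidation with a neutral, sterically governed oxidant; the axial angular CH3 (1,3 to C9) shields the lower face, so oxygen arrives anti to CH3 and to 10-OH (trans-epoxy alcohol, C8 R, C9 S), with the protic co-solvent suppressing hydroxyl-directed delivery.

**Compound list**
1 | (R)-4-[(tert-butyldimethylsilyl)oxy]cyclopent-2-en-1-one | O=C1C=C[C@H](O[Si](C)(C)C(C)(C)C)C1 | starting material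
2 | (3R,4R)-4-[(tert-butyldimethylsilyl)oxy]-3-methyl-1-[(trimethylsilyl)oxy]cyclopent-1-ene | C[C@@H]1C=C(O[Si](C)(C)C)C[C@H]1O[Si](C)(C)C(C)(C)C | intermediate
3 | (R)-4-[(tert-butyldimethylsilyl)oxy]-3-methylcyclopent-2-en-1-one | CC1=CC(=O)C[C@H]1O[Si](C)(C)C(C)(C)C | intermediate
4 | dimethyl 3-methylpentanedioate | COC(=O)CC(C)CC(=O)OC | starting material
5 | 4-methyl-1,2-bis[(trimethylsilyl)oxy]cyclopent-1-ene | CC1CC(O[Si](C)(C)C)=C(O[Si](C)(C)C)C1 | intermediate
6 | 5-[(tert-butyldimethylsilyl)oxy]-6,9-dimethyl-1,7-bis[(trimethylsilyl)oxy]tricyclo[5.3.0.0^2,6]decan-3-one (cis-anti-cis, cyclobutane anti to OTBS, C9 epimers) | C[Si](C)(C)O[C@@]12CC(C)C[C@]1(O[Si](C)(C)C)[C@]1(C)[C@H]2C(=O)C[C@H]1O[Si](C)(C)C(C)(C)C | intermediate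
7 | (1R,2R)-2-[(tert-butyldimethylsilyl)oxy]-11,12,13-trinordaucane-4,6,10-trione (C5 enolised, C8 epimers) | O=C1CC(C)CC(=O)[C@]2(C)C1C(=O)C[C@H]2O[Si](C)(C)C(C)(C)C | intermediate
8 | (1R,2R)-2,6,10-tris[(tert-butyldimethylsilyl)oxy]-11,12,13-trinordauca-5,9-dien-4-one (C8 epimers) | CC(C)(C)[Si](C)(C)OC=1CC(C)C=C(O[Si](C)(C)C(C)(C)C)[C@]2(C)C1C(=O)C[C@H]2O[Si](C)(C)C(C)(C)C | intermediate
9 | (1R,2R,4R)-2,6,10-tris[(tert-butyldimethylsilyl)oxy]dauca-5,9-dien-4-ol (C8 epimers; formed as its Ce/Mg alkoxide) | CC(C)(C)[Si](C)(C)OC=1CC(C)C=C(O[Si](C)(C)C(C)(C)C)[C@]2(C)C1[C@](O)(C(C)C)C[C@H]2O[Si](C)(C)C(C)(C)C | intermediate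
10 | (1R,2R,4R,5R)-2-[(tert-butyldimethylsilyl)oxy]-4-hydroxydaucane-6,10-dione (C8 epimers) | O=C1CC(C)CC(=O)[C@]2(C)[C@@H]1[C@](O)(C(C)C)C[C@H]2O[Si](C)(C)C(C)(C)C | intermediate
11 | 4-methoxybenzaldehyde | COc1ccc(C=O)cc1 | starting material
12 | (1R,2R,4R,5S,6S)-2-[(tert-butyldimethylsilyl)oxy]-6-hydroxy-10-oxodaucan-4-yl 4-methoxybenzoate (C8 epimers) | O[C@H]1CC(C)CC(=O)[C@]2(C)[C@@H]1[C@](OC(=O)c3ccc(OC)cc3)(C(C)C)C[C@H]2O[Si](C)(C)C(C)(C)C | intermediate
13 | (1R,2R,4R,5S,6S)-2-[(tert-butyldimethylsilyl)oxy]-4-hydroxy-10-oxodaucan-6-yl 4-methoxybenzoate (C8 epimers) | COc1ccc(C(=O)O[C@H]2CC(C)CC(=O)[C@]3(C)[C@@H]2[C@](O)(C(C)C)C[C@H]3O[Si](C)(C)C(C)(C)C)cc1 | intermediate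
14 | (1R,2R,4R,5S,6S)-2-[(tert-butyldimethylsilyl)oxy]-4-hydroxy-10-oxodauc-8-en-6-yl 4-methoxybenzoate | COc1ccc(C(=O)O[C@H]2CC(C)=CC(=O)[C@]3(C)[C@@H]2[C@](O)(C(C)C)C[C@H]3O[Si](C)(C)C(C)(C)C)cc1 | intermediate
15 | (1R,2R,4R,5S,6S)-2,4-dihydroxy-10-oxodauc-8-en-6-yl 4-methoxybenzoate | COc1ccc(C(=O)O[C@H]2CC(C)=CC(=O)[C@]3(C)[C@@H]2[C@](O)(C(C)C)C[C@H]3O)cc1 | intermediate
16 | (1R,2R,4R,5S,6S)-2-acetoxy-4-hydroxy-10-oxodauc-8-en-6-yl 4-methoxybenzoate | COc1ccc(C(=O)O[C@H]2CC(C)=CC(=O)[C@]3(C)[C@@H]2[C@](O)(C(C)C)C[C@H]3OC(C)=O)cc1 | intermediate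
17 | (1S,2R,4R,5S,6S,10S)-2-acetoxy-4,10-dihydroxydauc-8-en-6-yl 4-methoxybenzoate | COc1ccc(C(=O)O[C@H]2CC(C)=C[C@H](O)[C@]3(C)[C@@H]2[C@](O)(C(C)C)C[C@H]3OC(C)=O)cc1 | intermediate
18 | (1S,2R,4R,5S,6S,8R,9S,10R)-2-acetoxy-8,9-epoxy-4,10-dihydroxydaucan-6-yl 4-methoxybenzoate | COc1ccc(C(=O)O[C@H]2C[C@@]3(C)O[C@H]3[C@H](O)[C@]3(C)[C@@H]2[C@](O)(C(C)C)C[C@H]3OC(C)=O)cc1 | target

**Step count**
Total steps: 13. Longest linear sequence: 12 (steps 1, 2, 4–13 from 1; step 3 is a one-step side branch).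

**Three steps most likely to fail**

Step 7 (isopropyl addition to the vinylogous silyl ester). The bulky, basic isopropyl nucleophile may add sluggishly or reduce, the alkoxide may take the silyl group from O6, and the tertiary aldol may dehydrate on unmasking. The fallback sets out from 8 and returns at 10. It brings the three carbons in as an sp2 nucleophile: 2-propenylmagnesium bromide with CeCl3 at −78 °C (no β-hydrogen, smaller) gives the adduct (1R,2R,4R)-2,6,10-tris[(tert-butyldimethylsilyl)oxy]dauca-5,9,11-trien-4-ol F1. Buffered TBAF/AcOH then gives the isopropenyl carbinol (1R,2R,4S,5R)-2-[(tert-butyldimethylsilyl)oxy]-4-hydroxydauc-11-ene-6,10-dione F2. Hydrogenation of its only C=C (H2, Pd/C, EtOAc) delivers 10.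

Step 8 (the proposed tertiary-carbinol-directed Tishchenko/acyl shift). The tertiary Sm alkoxide may not form the hemiacetal, or the acyl group may stay on O4. The fallback uses known chemistry, sets out from 10 and returns at 13. Evans–Saksena reduction (Me4NBH(OAc)3, AcOH/MeCN, −20 °C) delivers hydride internally from the C4-bound borate to the same C6 face and gives the anti-diol (1R,2R,4R,5S,6S)-2-[(tert-butyldimethylsilyl)oxy]-4,6-dihydroxydaucan-10-one F3. Acylation of its only secondary hydroxyl with 4-methoxybenzoyl chloride (pyridine, DMAP, 0 °C) gives 13.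

Step 13 (epoxidation face). The free allylic 10-OH could steer the oxidant to the wrong face. The fallback sets out from 17 and returns at 18. The 10-OH is capped with TESCl/imidazole (the tertiary OH is inert) to give the 10-O-triethylsilyl ether of 17, (1R,2R,4R,5S,6S,10S)-2-acetoxy-4-hydroxy-10-[(triethylsilyl)oxy]dauc-8-en-6-yl 4-methoxybenzoate F4. mCPBA/NaHCO3 in CH2Cl2 then epoxidises anti to both the OTES group and the angular CH3, giving the 10-O-triethylsilyl ether of 18, (1R,2R,4R,5S,6S,8R,9S,10R)-2-acetoxy-8,9-epoxy-4-hydroxy-10-[(triethylsilyl)oxy]daucan-6-yl 4-methoxybenzoate F5. HF·pyridine removes the silyl group to give 18.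

**Further compounds**
F1 | step 7 | (1R,2R,4R)-2,6,10-tris[(tert-butyldimethylsilyl)oxy]dauca-5,9,11-trien-4-ol | CC(C)(C)[Si](C)(C)OC=1CC(C)C=C(O[Si](C)(C)C(C)(C)C)[C@]2(C)C1[C@](O)(C(C)=C)C[C@H]2O[Si](C)(C)C(C)(C)C
F2 | step 7 | (1R,2R,4S,5R)-2-[(tert-butyldimethylsilyl)oxy]-4-hydroxydauc-11-ene-6,10-dione | O=C1CC(C)CC(=O)[C@]2(C)[C@@H]1[C@](O)(C(C)=C)C[C@H]2O[Si](C)(C)C(C)(C)C
F3 | step 8 | (1R,2R,4R,5S,6S)-2-[(tert-butyldimethylsilyl)oxy]-4,6-dihydroxydaucan-10-one | O[C@H]1CC(C)CC(=O)[C@]2(C)[C@@H]1[C@](O)(C(C)C)C[C@H]2O[Si](C)(C)C(C)(C)C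
F4 | step 13 | (1R,2R,4R,5S,6S,10S)-2-acetoxy-4-hydroxy-10-[(triethylsilyl)oxy]dauc-8-en-6-yl 4-methoxybenzoate | COc1ccc(C(=O)O[C@H]2CC(C)=C[C@H](O[Si](CC)(CC)CC)[C@]3(C)[C@@H]2[C@](O)(C(C)C)C[C@H]3OC(C)=O)cc1
F5 | step 13 | (1R,2R,4R,5S,6S,8R,9S,10R)-2-acetoxy-8,9-epoxy-4-hydroxy-10-[(triethylsilyl)oxy]daucan-6-yl 4-methoxybenzoate | COc1ccc(C(=O)O[C@H]2C[C@@]3(C)O[C@H]3[C@H](O[Si](CC)(CC)CC)[C@]3(C)[C@@H]2[C@](O)(C(C)C)C[C@H]3OC(C)=O)cc1
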